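**Plan**

1. Retrosynthesis, late cuts: unmask the two phenols; form the upper epoxide (C-2/C-3) from the enone; cut the bond between the ketal carbon C-1 and the bridging oxygen, which is the retron of an oxidative spiroketalisation of a 4-aryloxy-1-naphthol by the C-1′ tertiary alcohol (locants are defined under the plan).
2. Lower unit: the C-4′ carbinol comes from the ketone and the C-2′/C-3′ epoxide from the enone, leaving a p-quinol (4-aryl-4-hydroxynaphthalen-1(4H)-one).
3. Central cut: the bonds C-4a′–C-4′ and C-8a′–C-1′ are broken together. Ring B carries on two neighbouring carbons a four-carbon bridge (C-1′ to C-4′) oxygenated at both ends, the retron of a 3,6-dioxygenated benzyne adding across a 2-methoxy-5-arylfuran. The furan oxygen becomes the C-1′ oxygen (later the bridging ketal oxygen) and the methoxy-bearing carbon becomes the C-4′ carbonyl.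
4. Tether: the aryl ether oxygen of the target (C-8′–O–C-1), peri to the furan-bearing C-8, makes the cycloaddition intramolecular, closes a seven-membered ring and fixes the regiochemistry.
5. Forward order: upper naphthalene by aryne/2-silyloxyfuran annulation (steps 1–3); diaryl ether, bromide, Dakin, MOM, Negishi (4–8); aryne cycloaddition and ketal collapse (9); lower epoxide and C-4′ carbinol (10, 11); spiroketal (12, 13); upper epoxide and deprotection (14, 15).
6. Stereochemistry: C-1′ arises racemic in step 9; the C-2′/C-3′ epoxide is directed cis to the C-1′ hydroxyl; (S)-CBS reduction sets C-4′ (S) by reagent control and turns the two C-1′ antipodes into separable diastereomers, which fixes the absolute configuration; C-1 is forced by the bicyclic ketal; the upper epoxide forms on the face of the bridging oxygen.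

Key step: step 9

Locants: each ten-carbon unit is numbered like a naphthalene, the upper unit with plain locants and the lower unit with primed ones. Upper unit: C-1 ketal carbon, C-2/C-3 epoxide, C-4 ketone, C-5 OH, C-6 Cl, C-8 bonded to C-1′. Lower unit: C-1′ tertiary C–O, C-2′/C-3′ epoxide, C-4′ CHOH, C-5′ OH, C-6′ Cl, C-8′ carries the ether oxygen. Ring B is the benzene ring of the lower unit. The ether oxygen joins C-1 and C-8′; the bridging oxygen joins C-1 and C-1′. The same locants are used for the aromatic precursors.

Remark: compounds 1, 3, 9 and 15 are taken as commercial; 7 and 21 to 23 are racemates, drawn as one antipode (for 21 to 23 the one that is carried on).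

**Step 1**
Reactants: 1 2-chloro-5-fluorophenol
Product: 2 1-chloro-4-fluoro-2-(methoxymethoxy)benzene
Conditions: MOMCl, i-Pr2NEt, CH2Cl2, 0 °C to rt
Reagents that add atoms: chloromethyl methyl ether, COCCl
Why: Williamson-type O-alkylation of the phenol gives the MOM ether, which masks the C-5 oxygen and later directs lithiation.

**Step 2**
Reactants: 3 furan-2(5H)-one
Product: 4 (furan-2-yloxy)triisopropylsilane
Conditions: i-Pr3SiOTf, Et3N, CH2Cl2, 0 °C
Reagents that add atoms: triisopropylsilyl trifluoromethanesulfonate, CC(C)[Si](OS(=O)(=O)C(F)(F)F)(C(C)C)C(C)C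
Why: Soft enolisation of the butenolide and O-silylation (silyl dienol ether formation) should give the 2-silyloxyfuran that supplies carbons C-1 to C-4.

**Step 3**
Reactants: 2 1-chloro-4-fluoro-2-(methoxymethoxy)benzene; 4 (furan-2-yloxy)triisopropylsilane
Product: 8 6-chloro-5-(methoxymethoxy)-4-(triisopropylsilyloxy)naphthalen-1-ol, via aryllithium 5 (not isolated), via aryne 6 (not isolated), via bridged silyl ketal 7 (not isolated)
Conditions: n-BuLi, THF, −78 °C; then 4 (2.5 equiv), −78 °C to rt; SiO2, CH2Cl2
Reagents that add atoms: none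
Why: Directed ortho-lithiation between F and OMOM and loss of LiF give the 3-alkoxyaryne 6, which undergoes an aryne–furan Diels–Alder reaction in which the unsubstituted α-carbon of 4 bonds to the aryne carbon remote from OMOM, and ring-opening aromatisation of ketal 7 then leaves the silyl ether peri to OMOM (C-4) and the free hydroxyl at C-1, with no stereocenter remaining.

**Step 4**
Reactants: 8 6-chloro-5-(methoxymethoxy)-4-(triisopropylsilyloxy)naphthalen-1-ol; 9 2-chloro-4,5-difluorobenzaldehyde
Product: 10 2-chloro-4-{[6-chloro-5-(methoxymethoxy)-4-(triisopropylsilyloxy)naphthalen-1-yl]oxy}-5-fluorobenzaldehyde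
Conditions: NaH, DMF, 0 °C to 40 °C
Reagents that add atoms: none
Why: Nucleophilic aromatic substitution (addition–elimination) of the naphthoxide at the fluorine para to the formyl group, fluoride being a far better leaving group than the ortho chloride, should form the diaryl ether, and the NaF formed is inert toward the silyl ether.

**Step 5**
Reactants: 10 2-chloro-4-{[6-chloro-5-(methoxymethoxy)-4-(triisopropylsilyloxy)naphthalen-1-yl]oxy}-5-fluorobenzaldehyde
Product: 11 4-{[8-bromo-6-chloro-5-(methoxymethoxy)-4-(triisopropylsilyloxy)naphthalen-1-yl]oxy}-2-chloro-5-fluorobenzaldehyde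
Conditions: NBS, MeCN, 0 °C to rt, dark
Reagents that add atoms: N-bromosuccinimide, O=C1CCC(=O)N1Br
Why: Electrophilic aromatic bromination should occur at C-8, the α-position para to the C-5 alkoxy group, while the formyl-bearing ring B is deactivated and C-3 is screened by the bulky silyl ether.

**Step 6**
Reactants: 11 4-{[8-bromo-6-chloro-5-(methoxymethoxy)-4-(triisopropylsilyloxy)naphthalen-1-yl]oxy}-2-chloro-5-fluorobenzaldehyde
Product: 13 4-{[8-bromo-6-chloro-5-(methoxymethoxy)-4-(triisopropylsilyloxy)naphthalen-1-yl]oxy}-2-chloro-5-fluorophenol, via aryl formate 12 (not isolated)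
Conditions: mCPBA, CH2Cl2, 0 °C to rt; then Et3N (cat.), MeOH, rt
Reagents that add atoms: 3-chloroperbenzoic acid, OOC(=O)c1cccc(Cl)c1
Why: Dakin-type Baeyer–Villiger oxidation with migration of the aryloxy-substituted aryl group turns the formyl group, which activated step 4, into a formate that is methanolysed to the C-5′ phenol.

**Step 7**
Reactants: 13 4-{[8-bromo-6-chloro-5-(methoxymethoxy)-4-(triisopropylsilyloxy)naphthalen-1-yl]oxy}-2-chloro-5-fluorophenol
Product: 14 8-bromo-6-chloro-1-[5-chloro-2-fluoro-4-(methoxymethoxy)phenoxy]-5-(methoxymethoxy)-4-(triisopropylsilyloxy)naphthalene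
Conditions: MOMCl, i-Pr2NEt, CH2Cl2, 0 °C to rt
Reagents that add atoms: chloromethyl methyl ether, COCCl
Why: O-alkylation gives the C-5′ MOM ether, which together with the neighbouring fluorine will direct the metalation of step 9.

**Step 8**
Reactants: 14 8-bromo-6-chloro-1-[5-chloro-2-fluoro-4-(methoxymethoxy)phenoxy]-5-(methoxymethoxy)-4-(triisopropylsilyloxy)naphthalene; 15 2-methoxyfuran
Product: 18 6-chloro-1-[5-chloro-2-fluoro-4-(methoxymethoxy)phenoxy]-8-(5-methoxyfuran-2-yl)-5-(methoxymethoxy)-4-(triisopropylsilyloxy)naphthalene, via furyllithium 16 (not isolated), via furylzinc chloride 17 (not isolated)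
Conditions: 15, n-BuLi, THF, −78 to 0 °C; ZnCl2, 0 °C; then 14, Pd(P(t-Bu)3)2 (5 mol%), THF, rt to 45 °C
Reagents that add atoms: none
Why: Negishi coupling, in which 2-methoxyfuran is lithiated at its free α-position and transmetalated to zinc, and zerovalent palladium inserts into the C–Br bond in preference to the two C–Cl bonds and the C–F bond.

**Step 9**
Reactants: 18 6-chloro-1-[5-chloro-2-fluoro-4-(methoxymethoxy)phenoxy]-8-(5-methoxyfuran-2-yl)-5-(methoxymethoxy)-4-(triisopropylsilyloxy)naphthalene
Product: 22 racemic p-quinol [C-1′ tertiary alcohol; C-2′=C-3′–C-4′=O enone; seven-membered aryl ether ring], via ring-B aryllithium 19 (not isolated), via ring-B aryne 20 (not isolated), via bridged methoxy ketal 21 (not isolated)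
Conditions: n-BuLi (1.1 equiv), THF, −78 °C, then warm to 0 °C; then 1 M HCl, THF, 0 °C
Reagents that add atoms: water, O
Why: n-BuLi removes the ring-B proton flanked by fluorine and the MOM ether, LiF is lost on warming, and the 3,6-dioxygenated aryne 20 is trapped in a [4+2] cycloaddition by the 2-methoxy-5-arylfuran on the neighbouring peri position, the closest known reaction type being the intramolecular benzyne–furan Diels–Alder reaction. Two rings close at once: the six-membered carbocycle of the lower unit, by bonding of the aryne carbons C-8a′ and C-4a′ to the furan termini C-1′ and C-4′ (7-oxanorbornadiene mode), and the seven-membered oxepine ring that holds the ether oxygen, because the diene terminus C-1′ sits at the end of the tether. C-1′ and C-4′ are formed as bridgeheads whose relative configuration is fixed by suprafacial addition across the furan, but nothing in 18 distinguishes the two furan faces, so 21 is racemic and only C-1′ survives as a stereocenter. Dilute acid opens the bridged ketal at the C-4′–O bond (oxocarbenium ion stabilised by OMe), water delivers the C-4′ carbonyl oxygen, and the former furan oxygen stays on C-1′ as the tertiary hydroxyl that later becomes the bridging ketal oxygen. The two oxygen substituents beside the triple bond (OMOM at C-5′, the ether oxygen at C-8′) are nearly equivalent and give no regiochemical bias, so it is the tether that decides: the aryne carbon next to the ether oxygen can only reach the naphthyl-bearing furan carbon. The step needs site-selective metalation, secured by the cooperative F/OMOM pair over the position between the ether oxygen and Cl, and a trap with no acidic α-hydrogen, secured by the 2,5-disubstituted furan.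

**Step 10**
Reactants: 22 racemic p-quinol
Product: 23 racemic syn-epoxy ketone [C-2′/C-3′ epoxide cis to the C-1′ hydroxyl; C-4′ ketone]
Conditions: t-BuOOH, benzyltrimethylammonium hydroxide (cat.), THF, 0 °C
Reagents that add atoms: tert-butyl hydroperoxide, CC(C)(C)OO
Why: Weitz–Scheffer nucleophilic epoxidation, in which the hydroperoxide anion is guided by hydrogen bonding to the C-1′ hydroxyl and the naphthyl group on C-1′ shields the other face, so the epoxide oxygen at C-2′ and C-3′ should be set cis to the C-1′ oxygen.

**Step 11**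
Reactants: 23 racemic syn-epoxy ketone
Product: 24 (4′S)-trans-epoxy diol [C-1′ hydroxyl and epoxide oxygen on one face; C-4′ hydroxyl on the other; single enantiomer]
Conditions: (S)-2-methyl-CBS-oxazaborolidine (1.0 equiv), catecholborane, toluene–CH2Cl2, −78 to −40 °C; MeOH, aq. NaHCO3; chromatography
Reagents that add atoms: none
Why: Corey–Bakshi–Shibata reduction with the ortho-disubstituted aryl ring as the large group should make C-4′ (S) in both antipodes of 23, which gives the trans-epoxy alcohol 24 from the antipode carried on and the separable cis diastereomer from the other, so this step fixes the absolute configuration; in the wanted antipode the reagent has to override hydride delivery anti to the epoxide oxygen, and any leakage there ends in the cis series, costing yield but not enantiomeric purity; catecholborane is chosen because a borate formed at the C-1′ oxygen carries no hydride to deliver.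

**Step 12**
Reactants: 24 (4′S)-trans-epoxy diol
Product: 25 C-4 naphthol [silyl ether removed]
Conditions: Bu4NF, AcOH (1:1), THF, 0 °C, argon
Reagents that add atoms: none
Why: Fluoride cleaves the aryl silyl ether (Si–F bond formation) and frees the C-4 naphthol, while the alcohols, the epoxide and the MOM ethers are untouched.

**Step 13**
Reactants: 25 C-4 naphthol
Product: 26 spiroketal enone [C-1 ketal with the ether oxygen and the bridging oxygen; C-2=C-3–C-4=O; both phenols as MOM ethers]
Conditions: PhI(OAc)2 (1.1 equiv), CF3CH2OH, −20 to 0 °C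
Reagents that add atoms: none
Why: Hypervalent-iodine oxidative dearomatisation of the 4-aryloxy-1-naphthol to a quinone monoketal, with five-membered ring closure at C-1 by the peri-positioned C-1′ tertiary hydroxyl; the new stereocenter C-1 has no choice, because the bridging oxygen and the ether oxygen must span C-1 and C-1′ in a bicyclo[3.2.1] ketal.

**Step 14**
Reactants: 26 spiroketal enone
Product: 27 bis-epoxide bis-MOM ether
Conditions: t-BuOOH, DBU, CH2Cl2, 0 °C
Reagents that add atoms: tert-butyl hydroperoxide, CC(C)(C)OO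
Why: Weitz–Scheffer epoxidation of the quinone-monoketal enone, in which the hydroperoxide should add to C-2 on the face of the one-atom oxygen bridge because the other face is covered by the ether oxygen and ring B, setting C-2 and C-3 with the epoxide oxygen cis to the bridging oxygen.

**Step 15**
Reactants: 27 bis-epoxide bis-MOM ether
Product: 28 target compound (CNP0289684.3)
Conditions: NaHSO4·SiO2, CH2Cl2, rt
Reagents that add atoms: none
Why: Acid-catalysed cleavage of the two aryl methoxymethyl acetals on a solid acid without a nucleophilic counter-ion, so that both epoxides and the ketal should survive.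

**Compound list**

1 | 2-chloro-5-fluorophenol | Oc1cc(F)ccc1Cl | starting material
2 | 1-chloro-4-fluoro-2-(methoxymethoxy)benzene | COCOc1cc(F)ccc1Cl | intermediate
3 | furan-2(5H)-one | O=C1C=CCO1 | starting material
4 | (furan-2-yloxy)triisopropylsilane | CC(C)[Si](Oc1ccco1)(C(C)C)C(C)C | intermediate
5 | [3-chloro-6-fluoro-2-(methoxymethoxy)phenyl]lithium (aryllithium) | COCOc1c([Li])c(F)ccc1Cl | intermediate
6 | 4-chloro-3-(methoxymethoxy)benzyne (aryne) | COCOC1=C(Cl)C=CC#C1 | intermediate
7 | racemic 6-chloro-5-(methoxymethoxy)-4-(triisopropylsilyloxy)-1,4-dihydro-1,4-epoxynaphthalene (bridged silyl ketal) | COCOc1c(Cl)ccc2c1[C@@]1(O[Si](C(C)C)(C(C)C)C(C)C)C=C[C@@H]2O1 | intermediate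
8 | 6-chloro-5-(methoxymethoxy)-4-(triisopropylsilyloxy)naphthalen-1-ol | Oc1ccc(O[Si](C(C)C)(C(C)C)C(C)C)c2c(OCOC)c(Cl)ccc12 | intermediate
9 | 2-chloro-4,5-difluorobenzaldehyde | O=Cc1cc(F)c(F)cc1Cl | starting material
10 | 2-chloro-4-{[6-chloro-5-(methoxymethoxy)-4-(triisopropylsilyloxy)naphthalen-1-yl]oxy}-5-fluorobenzaldehyde | O=Cc1cc(F)c(Oc2ccc(O[Si](C(C)C)(C(C)C)C(C)C)c3c(OCOC)c(Cl)ccc23)cc1Cl | intermediate
11 | 4-{[8-bromo-6-chloro-5-(methoxymethoxy)-4-(triisopropylsilyloxy)naphthalen-1-yl]oxy}-2-chloro-5-fluorobenzaldehyde | O=Cc1cc(F)c(Oc2ccc(O[Si](C(C)C)(C(C)C)C(C)C)c3c(OCOC)c(Cl)cc(Br)c23)cc1Cl | intermediate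
12 | formate ester of phenol 13 (aryl formate) | O=COc1cc(F)c(Oc2ccc(O[Si](C(C)C)(C(C)C)C(C)C)c3c(OCOC)c(Cl)cc(Br)c23)cc1Cl | intermediate
13 | 4-{[8-bromo-6-chloro-5-(methoxymethoxy)-4-(triisopropylsilyloxy)naphthalen-1-yl]oxy}-2-chloro-5-fluorophenol | Oc1cc(F)c(Oc2ccc(O[Si](C(C)C)(C(C)C)C(C)C)c3c(OCOC)c(Cl)cc(Br)c23)cc1Cl | intermediate
14 | 8-bromo-6-chloro-1-[5-chloro-2-fluoro-4-(methoxymethoxy)phenoxy]-5-(methoxymethoxy)-4-(triisopropylsilyloxy)naphthalene | COCOc1cc(F)c(Oc2ccc(O[Si](C(C)C)(C(C)C)C(C)C)c3c(OCOC)c(Cl)cc(Br)c23)cc1Cl | intermediate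
15 | 2-methoxyfuran | COc1ccco1 | starting material
16 | (5-methoxyfuran-2-yl)lithium (furyllithium) | COc1ccc([Li])o1 | intermediate
17 | (5-methoxyfuran-2-yl)zinc chloride (furylzinc chloride) | COc1ccc([Zn]Cl)o1 | intermediate
18 | 6-chloro-1-[5-chloro-2-fluoro-4-(methoxymethoxy)phenoxy]-8-(5-methoxyfuran-2-yl)-5-(methoxymethoxy)-4-(triisopropylsilyloxy)naphthalene | COCOc1cc(F)c(Oc2ccc(O[Si](C(C)C)(C(C)C)C(C)C)c3c(OCOC)c(Cl)cc(-c4ccc(OC)o4)c23)cc1Cl | intermediate
19 | ring-B aryllithium of 18 (lithium between F and OMOM) | COCOc1c([Li])c(F)c(Oc2ccc(O[Si](C(C)C)(C(C)C)C(C)C)c3c(OCOC)c(Cl)cc(-c4ccc(OC)o4)c23)cc1Cl | intermediate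
20 | ring-B aryne of 18 (triple bond between C-4a′ and C-8a′; flanked by OMOM and the ether oxygen) | COCOC1=C(Cl)C=C(Oc2ccc(O[Si](C(C)C)(C(C)C)C(C)C)c3c(OCOC)c(Cl)cc(-c4ccc(OC)o4)c23)C#C1 | intermediate
21 | racemic bridged methoxy ketal (oxygen bridge from C-1′ to C-4′; OMe on C-4′; C-2′=C-3′ alkene; C-1′ bonded to C-8) | COCOc1c(Cl)cc2Oc3ccc(O[Si](C(C)C)(C(C)C)C(C)C)c4c(OCOC)c(Cl)cc(c34)[C@@]3(O5)C=C[C@@]5(OC)c1c23 | intermediate
22 | racemic p-quinol (C-1′ tertiary alcohol bonded to C-8; C-2′=C-3′–C-4′=O; C-4 OTIPS; C-5 and C-5′ OMOM) | COCOc1c(Cl)cc2Oc3ccc(O[Si](C(C)C)(C(C)C)C(C)C)c4c(OCOC)c(Cl)cc(c34)[C@@]3(O)C=CC(=O)c1c23 | intermediate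
23 | racemic syn-epoxy ketone (C-2′/C-3′ epoxide cis to the C-1′ hydroxyl; C-4′ ketone) | COCOc1c(Cl)cc2Oc3ccc(O[Si](C(C)C)(C(C)C)C(C)C)c4c(OCOC)c(Cl)cc(c34)[C@@]3(O)[C@@H]4O[C@@H]4C(=O)c1c23 | intermediate
24 | (4′S)-trans-epoxy diol (C-1′ hydroxyl and epoxide oxygen cis; C-4′ hydroxyl trans to both; single enantiomer) | COCOc1c(Cl)cc2Oc3ccc(O[Si](C(C)C)(C(C)C)C(C)C)c4c(OCOC)c(Cl)cc(c34)[C@@]3(O)[C@@H]4O[C@@H]4[C@@H](O)c1c23 | intermediate
25 | C-4 naphthol (24 without the silyl group) | COCOc1c(Cl)cc2Oc3ccc(O)c4c(OCOC)c(Cl)cc(c34)[C@@]3(O)[C@@H]4O[C@@H]4[C@@H](O)c1c23 | intermediate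
26 | spiroketal enone (C-1 ketal; C-2=C-3–C-4=O; lower epoxide and C-4′ hydroxyl as in the target; C-5 and C-5′ OMOM) | O=C1c2c(OCOC)c(Cl)cc3c2[C@@]2(Oc4cc(Cl)c(OCOC)c5c4[C@]3(O2)[C@@H]2O[C@@H]2[C@H]5O)C=C1 | intermediate
27 | bis-epoxide bis-MOM ether (target with C-5 and C-5′ OMOM) | O=C1c2c(OCOC)c(Cl)cc3c2[C@@]2(Oc4cc(Cl)c(OCOC)c5c4[C@]3(O2)[C@@H]2O[C@@H]2[C@H]5O)[C@@H]2O[C@H]12 | intermediate
28 | target compound CNP0289684.3 | O=C1c2c(O)c(Cl)cc3c2[C@@]2(Oc4cc(Cl)c(O)c5c4[C@]3(O2)[C@@H]2O[C@@H]2[C@H]5O)[C@@H]2O[C@H]12 | target

**Step count and risks**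

Total step count: 15. Longest linear sequence: 14 steps (steps 1 and 3 to 15; step 2 is a one-step side branch).

The three steps most likely to fail:

Step 9 (aryne cycloaddition and ketal collapse). What may go wrong: loss of the acid- and base-sensitive 2-methoxyfuran before the aryne is formed (ring metalation or hydrolysis), or collapse of the bridged ketal along paths that do not end in the ketone. The fallback brings in the C-4′ oxidation level afterwards instead of carrying it in the diene, and sets out from bromide 14. Stille coupling with tributyl(furan-2-yl)stannane (Pd(PPh3)4, CuI, DMF, 80 °C) should give the furan-2-yl ether F1. The same lithiation and LiF elimination (n-BuLi, THF, −78 to 0 °C) with intramolecular aryne–furan cycloaddition should give the racemic 1,4-epoxy-1,4-dihydronaphthalene F2. Catalytic p-TsOH in CH2Cl2 should open the oxygen bridge at the doubly benzylic C-1′–O bond and aromatise to the 4-aryl-1-naphthol F3. Hydroxylative dearomatisation with PhI(OAc)2 in MeCN–H2O at 0 °C should then place the hydroxyl at C-1′, para to the naphthol oxygen, and the route is rejoined at 22.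

Step 11 (reagent-controlled reduction of the racemate). What may go wrong: erosion of reagent control in the wanted antipode, where the oxazaborolidine must override the substrate's own preference for hydride delivery anti to the epoxide oxygen, so that much of the material is diverted to cis-epoxy diols. The fallback accepts the substrate preference and corrects it by inversion, setting out from 23. NaBH4 with CeCl3·7H2O in MeOH at −78 °C should give the racemic cis-epoxy diol F4. Mitsunobu reaction of the secondary hydroxyl with (S)-O-methylmandelic acid (PPh3, diisopropyl azodicarboxylate, THF, 0 °C to rt) should invert C-4′ and give two diastereomeric trans esters that are separated by chromatography or crystallisation, the wanted one being the mandelate F5. K2CO3 in MeOH at 0 °C then returns 24.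

Step 13 (oxidative spiroketalisation). What may go wrong: capture of the oxidised naphthol by solvent or acetate instead of the hindered tertiary hydroxyl, or competing oxidation of ring B. The fallback forms the ketal in two stages from 25. PhI(OAc)2 in MeOH at −20 °C should give the mixed methyl aryl quinone monoketal F6 as a mixture of C-1 epimers. Catalytic pyridinium p-toluenesulfonate with 4 Å molecular sieves in toluene at 50 °C should then exchange the methoxy group for the C-1′ hydroxyl through the planar oxocarbenium ion, so both epimers converge, and the route is rejoined at 26.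

**Further compounds**

F1 | step 9 | 6-chloro-1-[5-chloro-2-fluoro-4-(methoxymethoxy)phenoxy]-8-(furan-2-yl)-5-(methoxymethoxy)-4-(triisopropylsilyloxy)naphthalene | COCOc1cc(F)c(Oc2ccc(O[Si](C(C)C)(C(C)C)C(C)C)c3c(OCOC)c(Cl)cc(-c4ccco4)c23)cc1Cl
F2 | step 9 | racemic 1,4-epoxy-1,4-dihydronaphthalene (oxygen bridge from C-1′ to C-4′; hydrogen on C-4′; C-1′ bonded to C-8), drawn as one antipode | COCOc1c(Cl)cc2Oc3ccc(O[Si](C(C)C)(C(C)C)C(C)C)c4c(OCOC)c(Cl)cc(c34)[C@@]3(O5)C=C[C@H]5c1c23
F3 | step 9 | 4-aryl-1-naphthol (naphthol hydroxyl on C-4′; C-1′ bonded to C-8; seven-membered aryl ether ring) | COCOc1c(Cl)cc2Oc3ccc(O[Si](C(C)C)(C(C)C)C(C)C)c4c(OCOC)c(Cl)cc(c34)-c3ccc(O)c1c23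
F4 | step 11 | racemic cis-epoxy diol (C-4′ hydroxyl cis to the epoxide oxygen and to the C-1′ hydroxyl), drawn as the antipode that is carried on | COCOc1c(Cl)cc2Oc3ccc(O[Si](C(C)C)(C(C)C)C(C)C)c4c(OCOC)c(Cl)cc(c34)[C@@]3(O)[C@@H]4O[C@@H]4[C@H](O)c1c23
F5 | step 11 | (S)-O-methylmandelate of 24 at the C-4′ oxygen | COCOc1c(Cl)cc2Oc3ccc(O[Si](C(C)C)(C(C)C)C(C)C)c4c(OCOC)c(Cl)cc(c34)[C@@]3(O)[C@@H]4O[C@@H]4[C@@H](OC(=O)[C@@H](OC)c4ccccc4)c1c23
F6 | step 13 | mixed methyl aryl quinone monoketal (C-1 bears OMe and the ether oxygen; C-2=C-3–C-4=O; C-1′ hydroxyl free; C-1 epimers) | COCOc1c(Cl)cc2OC3(OC)C=CC(=O)c4c(OCOC)c(Cl)cc(c34)[C@@]3(O)[C@@H]4O[C@@H]4[C@@H](O)c1c23
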